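Count how long the target sits beside catalyst in each set-up, and ask first what a tie between the best two takes.

in all of them: precatalyst 0.10 mM

| flask | substrate | partner | remark | time |
|---|---|---|---|---|
| elm | 0.050 M | 0.0750 M | a single well-mixed tank run continuously and read at steady state, 5.0 h in it on average |  |
| oak | 0.050 M | 0.0750 M | everything together in a closed stirred flask, run for 5.0 h | 5.0 h |
| cedar | 0.050 M | 0.0750 M (fed, over 4.00 h) | all but partner at the start; partner goes in evenly over 4.00 h, the run ends at 5.0 h | 5.0 h |
| maple | 0.050 M (fed, over 4.00 h) | 0.0750 M | all but substrate at the start; substrate goes in evenly over 4.00 h, the run ends at 5.0 h | 5.0 h |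

    partner + precatalyst → catalyst + spent reagent (k1 = 0.176 M⁻¹ min⁻¹)
    partner → decomposed reagent (k2 = 9.36 × 10⁻⁴ min⁻¹)
    substrate + partner + catalyst → target + catalyst, rate k3*[substrate]*[partner]*[catalyst]/(1 + ([substrate]/sat3)) (sat3 = 1.14 mM, k3 = 2.37 × 10⁵ M⁻² min⁻¹)
    target + catalyst ⇌ isomer of the product + catalyst, rate k4*[catalyst]*[target] forward; the back reaction follows from the equilibrium constant (K4 = 0.413, k4 = 6.45 M⁻¹ min⁻¹)

- the stated concentrations are those of everything mixed, before any reaction; amounts are the same in each set-up
- the feed brings no volume worth counting
- run time (oak): 5.0 h

- the set-up with the highest amount of target at the outlet or at the end, in percent of the substrate put in ("none" if the first two lie within 2 percentage points) (elm / oak / cedar / maple / none)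
- amount of target at the outlet or at the end, in percent of the substrate put in, elm
- amount of target at the outlet or at the end, in percent of the substrate put in, oak
- amount of target at the outlet or at the end, in percent of the substrate put in, cedar
- amount of target at the outlet or at the end, in percent of the substrate put in, maple

1. I take all substrate as converted in oak, cedar and maple, with partner charged 0.0250 M above substrate, so I count their loss of target as isomer.

2. The forward and back constants of the isomerisation, summed at the whole precatalyst charge and multiplied by the run, give what I call the drift clock, 0.662.

3. With all target present from the start and all precatalyst active, that clock gives a ceiling of 14.2% isomer; the margin is 2 percentage points, so a tie asks the best two to use nearly the same part of the clock.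

4. I replace the rising catalyst curve by its mean. In oak and maple I set partner midway between its charge and the excess, which gives 2.64 activation times per run and a mean catalyst share of 64.8%.

5. In cedar I set partner at the excess, which gives 1.32 activation times and a share of 44.5%, lower than in oak and maple.

6. If I take the target in cedar and maple as made evenly over the feed, it has a mean age of 60.0% of the run, so I reckon oak at 89.8%, maple at 93.4% and cedar at 95.3%. In oak I have let the target stand from the first minute, so I hold the oak figure as a low one.

7. Cedar leads by 1.9 points, just inside the margin of 2 points, so taken strictly my reckoning reads as a tie, though one that leans to cedar; elm's tank I leave unreckoned.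

The forecast names cedar, with 90%, 90%, 95% and 92% for elm, oak, cedar and maple, on the ground that “Feeding partner slowly delays both catalyst activation and product formation”.

The simulation gives cedar, with elm 89.8%, oak 91.2%, cedar 95.8% and maple 92.4%, so cedar stands 3.4 points above maple.

Maple's 7.62% isomer at 5.00 h reads back through the clock as a used share of 45.6%, against my 38.9%. The neighbour of maple charged with 4.0 × 10⁻⁴ M of precatalyst has a clock of 2.65, and at maple's used share I reckon 20.5% isomer for it. That neighbour ends with 20.0% isomer and 80.0% target.

The constants used here were drawn at random within sensible limits; no experiment stands behind them.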